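**Retrosynthetic overview**
1. The two sulfate esters go on late, onto the only free hydroxyls (3-OH and 3'-OH) of a 5,4'-di-O-benzyl flavonol; hydrogenolysis then frees 5-OH and 4'-OH.
2. The 3-OH comes from epoxidation and rearrangement of the corresponding flavone; the 3'-OH is carried as a MOM ether.
3. The route rests on the C2=C3 double bond of ring C: C3 is bonded to the C4 carbonyl carbon, and C2 carries both O1 and ring B. It is disconnected as an intramolecular Wittig olefination in which a ring A phenacyl ylide carbon (future C3) attacks the carbonyl of a ring B aryl ester (future C2).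
4. The ylide ester is assembled from a phenolic ring A ylide (2',6'-dihydroxy-4'-methoxyacetophenone: benzylation, alpha-bromination, PPh3, base) and a ring B acid chloride (3,4-dihydroxybenzaldehyde: benzylation, MOM protection, oxidation, chlorination).
5. Rings A and B are bought; ring C is the only ring formed.

Key step: step 9

Assumption: the target is taken as the free bis(hydrogen sulfate) as drawn. Aryl hydrogen sulfates hydrolyse under their own acidity, so the disodium salt is the storage form and the free acid is liberated cold by cation exchange only at the very end. Flavonoid numbering (O1, C2 to C4, ring A C5 to C8, ring B primed) is used in the comments.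

**Route**

Step 1
Reactants: 1 1-(2,6-dihydroxy-4-methoxyphenyl)ethanone
Product: 2 1-[2-(benzyloxy)-6-hydroxy-4-methoxyphenyl]ethanone
Conditions: BnBr (1.05 equiv), K2CO3, acetone, reflux
Reagents that add atoms: benzyl bromide, BrCc1ccccc1
Why: Williamson ether synthesis on a symmetric diol, which should stop at the mono-ether because the remaining hydroxyl is locked in a hydrogen bond to the ketone and only one equivalent of halide is supplied.

Step 2
Reactants: 2 1-[2-(benzyloxy)-6-hydroxy-4-methoxyphenyl]ethanone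
Product: 4 1-[2-(benzyloxy)-6-hydroxy-4-methoxyphenyl]-2-bromoethanone, via silyl enol ether 3 (not isolated)
Conditions: Me3SiOTf (2.3 equiv), Et3N, CH2Cl2, 0 °C; NBS (1.0 equiv), THF, −78 °C; 1 M HCl, THF, 0 °C
Reagents that add atoms: N-bromosuccinimide, O=C1CCC(=O)N1Br
Why: Soft enolisation to the silyl enol ether followed by electrophilic alpha-bromination with NBS, in which the enol ether should react far faster at −78 °C than the electron-rich ring, while the acidic work-up cleaves the aryl silyl ether and avoids base-induced closure to a benzofuran-3-one.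

Step 3
Reactants: 4 1-[2-(benzyloxy)-6-hydroxy-4-methoxyphenyl]-2-bromoethanone
Product: 6 1-[2-(benzyloxy)-6-hydroxy-4-methoxyphenyl]-2-(triphenyl-lambda5-phosphanylidene)ethanone, via phosphonium bromide 5 (not isolated)
Conditions: PPh3 (1.05 equiv), CH2Cl2, rt; then 1 M aq Na2CO3, rt
Reagents that add atoms: triphenylphosphine, c1ccc(cc1)P(c1ccccc1)c1ccccc1
Why: SN2 quaternisation of PPh3 by the primary phenacyl bromide, then deprotonation of the acidic phosphonium methylene by carbonate to the keto-stabilised ylide, the less acidic hydrogen-bonded phenol staying protonated.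

Step 4
Reactants: 7 3,4-dihydroxybenzaldehyde
Product: 8 4-(benzyloxy)-3-hydroxybenzaldehyde
Conditions: BnBr (1.0 equiv), NaHCO3, NaI (cat.), DMF, 40 °C
Reagents that add atoms: benzyl bromide, BrCc1ccccc1
Why: Regioselective Williamson etherification, since the weak base ionises only the more acidic 4-OH, which is para to the formyl group.

Step 5
Reactants: 8 4-(benzyloxy)-3-hydroxybenzaldehyde
Product: 9 4-(benzyloxy)-3-(methoxymethoxy)benzaldehyde
Conditions: MOMCl, iPr2NEt, CH2Cl2, 0 °C to rt
Reagents that add atoms: chloromethyl methyl ether, COCCl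
Why: O-alkylation of the phenol by the reactive alpha-chloro ether (MOM ether formation) under amine base.

Step 6
Reactants: 9 4-(benzyloxy)-3-(methoxymethoxy)benzaldehyde
Product: 10 4-(benzyloxy)-3-(methoxymethoxy)benzoic acid
Conditions: NaClO2, NaH2PO4, 2-methyl-2-butene, t-BuOH–H2O, rt
Reagents that add atoms: sodium chlorite, [Na+].[O-]Cl=O
Why: Pinnick oxidation of the aldehyde, in which the phosphate buffer is too mild to cleave the MOM acetal and the alkene scavenger keeps hypochlorous acid away from the electron-rich ring.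

Step 7
Reactants: 10 4-(benzyloxy)-3-(methoxymethoxy)benzoic acid
Product: 11 4-(benzyloxy)-3-(methoxymethoxy)benzoyl chloride
Conditions: 1-chloro-N,N,2-trimethylprop-1-en-1-amine (1.1 equiv), CH2Cl2, 0 °C to rt; concentrated and used crude
Reagents that add atoms: 1-chloro-N,N,2-trimethylprop-1-en-1-amine, CC(C)=C(Cl)N(C)C
Why: Acid chloride formation with the Ghosez alpha-chloroenamine, which releases a neutral amide instead of HCl and so should spare the MOM ether.

Step 8
Reactants: 6 1-[2-(benzyloxy)-6-hydroxy-4-methoxyphenyl]-2-(triphenyl-lambda5-phosphanylidene)ethanone; 11 4-(benzyloxy)-3-(methoxymethoxy)benzoyl chloride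
Product: 12 3-(benzyloxy)-5-methoxy-2-[(triphenyl-lambda5-phosphanylidene)acetyl]phenyl 4-(benzyloxy)-3-(methoxymethoxy)benzoate
Conditions: 11 (1.05 equiv, slow addition), pyridine, CH2Cl2, −20 °C to rt; cold aq NaHCO3 wash; used at once
Reagents that add atoms: none
Why: Einhorn-type O-acylation of a phenol by an acid chloride in pyridine, in which the hard N-acylpyridinium ion should be taken up by the phenolic oxygen rather than by the delocalised ylide carbon, one equivalent at low temperature limits C-acylation, and the NaHCO3 wash returns any protonated material to the free ylide.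

Step 9
Reactants: 12 3-(benzyloxy)-5-methoxy-2-[(triphenyl-lambda5-phosphanylidene)acetyl]phenyl 4-(benzyloxy)-3-(methoxymethoxy)benzoate
Product: 13 5-(benzyloxy)-2-[4-(benzyloxy)-3-(methoxymethoxy)phenyl]-7-methoxy-4H-chromen-4-one
Conditions: toluene, reflux (110 °C)
Reagents that add atoms: none
Why: The nucleophilic ylide carbon (future C3) adds to the carbonyl of the neighbouring aroate (future C2) to give a betaine that closes to a 1,2-oxaphosphetane, and its cycloreversion expels triphenylphosphine oxide and leaves the C2=C3 double bond. The closest known reaction type is the intramolecular Wittig olefination of an ester carbonyl by an acyl-stabilised phosphorane, the established conversion of (2-aroyloxyphenacylidene)phosphoranes into flavones. Ring C closes in a 6-exo-trig mode, the attacked C=O being exocyclic to the forming pyranone. No stereocentre is created. The selectivity needed is collapse of the tetrahedral adduct to the alkene rather than expulsion of the ring A aryloxide, which would amount to an O-to-C acyl shift giving a diacyl ylide; base-free, non-polar conditions disfavour that charge-separated pair, whereas loss of the phosphine oxide with formation of the aromatic 4-pyranone is irreversible. The benzyl and MOM ethers are inert to neutral heating.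

Step 10
Reactants: 13 5-(benzyloxy)-2-[4-(benzyloxy)-3-(methoxymethoxy)phenyl]-7-methoxy-4H-chromen-4-one
Product: 15 5-(benzyloxy)-2-[4-(benzyloxy)-3-(methoxymethoxy)phenyl]-3-hydroxy-7-methoxy-4H-chromen-4-one, via 2,3-epoxyflavanone 14 (not isolated)
Conditions: dimethyldioxirane (3 equiv, acetone solution), CH2Cl2, 0 °C to rt, dark; then p-TsOH·H2O (cat.), CHCl3, rt
Reagents that add atoms: dimethyldioxirane, CC1(C)OO1
Why: Dioxirane epoxidation of the C2=C3 bond of a fully O-protected flavone, then acid-catalysed oxirane opening at C2 (cation stabilised by O1 and ring B) and loss of H3 to give the flavonol, so the two racemic epoxide stereocentres are destroyed again.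

Step 11
Reactants: 15 5-(benzyloxy)-2-[4-(benzyloxy)-3-(methoxymethoxy)phenyl]-3-hydroxy-7-methoxy-4H-chromen-4-one
Product: 16 5-(benzyloxy)-2-[4-(benzyloxy)-3-hydroxyphenyl]-3-hydroxy-7-methoxy-4H-chromen-4-one
Conditions: 2 M aq HCl, MeOH–THF, 45 °C
Reagents that add atoms: none
Why: Acid-catalysed solvolysis of the aryl MOM acetal, which should proceed under dilute acid at moderate temperature well before the benzyl ethers are touched.

Step 12
Reactants: 16 5-(benzyloxy)-2-[4-(benzyloxy)-3-hydroxyphenyl]-3-hydroxy-7-methoxy-4H-chromen-4-one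
Product: 17 disodium 5-(benzyloxy)-2-[4-(benzyloxy)-3-(sulfonatooxy)phenyl]-7-methoxy-4-oxo-4H-chromen-3-yl sulfate
Conditions: SO3·pyridine (8 equiv), pyridine, 55 °C; then aq NaHCO3; C18 desalting
Reagents that add atoms: sulfur trioxide pyridine complex, O=S(=O)([O-])[n+]1ccccc1; sodium hydrogen carbonate, [Na+].OC([O-])=O
Why: O-sulfonation with an amine–SO3 complex, regiodefined because 3-OH and 3'-OH are the only free hydroxyls, with excess reagent and warming to drive the hindered, hydrogen-bonded 3-OH to completion and neutralisation to the stable sodium salt.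

Step 13
Reactants: 17 disodium 5-(benzyloxy)-2-[4-(benzyloxy)-3-(sulfonatooxy)phenyl]-7-methoxy-4-oxo-4H-chromen-3-yl sulfate
Product: 18 2-[4-hydroxy-3-(sulfooxy)phenyl]-5-hydroxy-7-methoxy-4-oxo-4H-chromen-3-yl hydrogen sulfate
Conditions: H2 (1 atm), Pd/C (10 wt%), MeOH–H2O, rt; then sulfonic acid cation-exchange resin (H+ form), H2O, 0 °C; freeze-dry
Reagents that add atoms: none
Why: Catalytic hydrogenolysis of the two aryl benzyl ethers on palladium on carbon, to which aryl sulfate monoester salts and the tetrasubstituted C2=C3 bond should be inert, followed by cold cation exchange to the free acid.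

**Compound list**
1 | 1-(2,6-dihydroxy-4-methoxyphenyl)ethanone | COc1cc(O)c(C(C)=O)c(O)c1 | starting material
2 | 1-[2-(benzyloxy)-6-hydroxy-4-methoxyphenyl]ethanone | COc1cc(O)c(C(C)=O)c(OCc2ccccc2)c1 | intermediate
3 | ({1-[2-(benzyloxy)-4-methoxy-6-(trimethylsilyloxy)phenyl]ethenyl}oxy)trimethylsilane (silyl enol ether, not isolated) | C=C(O[Si](C)(C)C)c1c(OCc2ccccc2)cc(OC)cc1O[Si](C)(C)C | intermediate
4 | 1-[2-(benzyloxy)-6-hydroxy-4-methoxyphenyl]-2-bromoethanone | COc1cc(O)c(C(=O)CBr)c(OCc2ccccc2)c1 | intermediate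
5 | {2-[2-(benzyloxy)-6-hydroxy-4-methoxyphenyl]-2-oxoethyl}triphenylphosphonium bromide (not isolated) | COc1cc(O)c(C(=O)C[P+](c2ccccc2)(c2ccccc2)c2ccccc2)c(OCc2ccccc2)c1.[Br-] | intermediate
6 | 1-[2-(benzyloxy)-6-hydroxy-4-methoxyphenyl]-2-(triphenyl-lambda5-phosphanylidene)ethanone | COc1cc(O)c(C(=O)C=P(c2ccccc2)(c2ccccc2)c2ccccc2)c(OCc2ccccc2)c1 | intermediate
7 | 3,4-dihydroxybenzaldehyde | O=Cc1ccc(O)c(O)c1 | starting material
8 | 4-(benzyloxy)-3-hydroxybenzaldehyde | O=Cc1ccc(OCc2ccccc2)c(O)c1 | intermediate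
9 | 4-(benzyloxy)-3-(methoxymethoxy)benzaldehyde | COCOc1cc(C=O)ccc1OCc1ccccc1 | intermediate
10 | 4-(benzyloxy)-3-(methoxymethoxy)benzoic acid | COCOc1cc(C(=O)O)ccc1OCc1ccccc1 | intermediate
11 | 4-(benzyloxy)-3-(methoxymethoxy)benzoyl chloride | COCOc1cc(C(=O)Cl)ccc1OCc1ccccc1 | intermediate
12 | 3-(benzyloxy)-5-methoxy-2-[(triphenyl-lambda5-phosphanylidene)acetyl]phenyl 4-(benzyloxy)-3-(methoxymethoxy)benzoate | COCOc1cc(C(=O)Oc2cc(OC)cc(OCc3ccccc3)c2C(=O)C=P(c2ccccc2)(c2ccccc2)c2ccccc2)ccc1OCc1ccccc1 | intermediate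
13 | 5-(benzyloxy)-2-[4-(benzyloxy)-3-(methoxymethoxy)phenyl]-7-methoxy-4H-chromen-4-one | COCOc1cc(-c2cc(=O)c3c(OCc4ccccc4)cc(OC)cc3o2)ccc1OCc1ccccc1 | intermediate
14 | 5-(benzyloxy)-2-[4-(benzyloxy)-3-(methoxymethoxy)phenyl]-2,3-epoxy-7-methoxy-2,3-dihydro-4H-chromen-4-one (racemic, cis-fused oxirane, one enantiomer drawn, not isolated) | O=C1c2c(OCc3ccccc3)cc(OC)cc2O[C@@]2(c3ccc(OCc4ccccc4)c(OCOC)c3)O[C@@H]12 | intermediate
15 | 5-(benzyloxy)-2-[4-(benzyloxy)-3-(methoxymethoxy)phenyl]-3-hydroxy-7-methoxy-4H-chromen-4-one | COCOc1cc(-c2oc3cc(OC)cc(OCc4ccccc4)c3c(=O)c2O)ccc1OCc1ccccc1 | intermediate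
16 | 5-(benzyloxy)-2-[4-(benzyloxy)-3-hydroxyphenyl]-3-hydroxy-7-methoxy-4H-chromen-4-one | Oc1cc(-c2oc3cc(OC)cc(OCc4ccccc4)c3c(=O)c2O)ccc1OCc1ccccc1 | intermediate
17 | disodium 5-(benzyloxy)-2-[4-(benzyloxy)-3-(sulfonatooxy)phenyl]-7-methoxy-4-oxo-4H-chromen-3-yl sulfate | COc1cc(OCc2ccccc2)c2c(=O)c(OS(=O)(=O)[O-])c(-c3ccc(OCc4ccccc4)c(OS(=O)(=O)[O-])c3)oc2c1.[Na+].[Na+] | intermediate
18 | 2-[4-hydroxy-3-(sulfooxy)phenyl]-5-hydroxy-7-methoxy-4-oxo-4H-chromen-3-yl hydrogen sulfate | COc1cc(O)c2c(=O)c(OS(=O)(=O)O)c(-c3ccc(O)c(OS(=O)(=O)O)c3)oc2c1 | target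

**Step count**
Total: 13 steps. Longest linear sequence: 10 steps (7 to 18, steps 4 to 13); the ring A branch (1 to 6) is 3 steps.

**Steps most likely to fail**

Step 8 (acylation giving the ylide ester). The acyl group may be delivered to the ylide carbon instead of the phenolic oxygen, giving a doubly stabilised diacyl ylide that cannot olefinate, or a second acylation may follow. The fallback reverses the order, so that the ylide is only created once the ester is in place. It sets out from 2 and 11. The phenol of 2 is acylated with 11 (pyridine, DMAP cat., CH2Cl2; aq NaHCO3 work-up) to give 2-acetyl-3-(benzyloxy)-5-methoxyphenyl 4-(benzyloxy)-3-(methoxymethoxy)benzoate F1. Kinetic enolisation with in-flask trapping (LiN(SiMe3)2, Me3SiCl, THF, −78 °C) should give the silyl enol ether 3-(benzyloxy)-5-methoxy-2-[1-(trimethylsilyloxy)ethenyl]phenyl 4-(benzyloxy)-3-(methoxymethoxy)benzoate F2 before the enolate can attack the ester. NBS at −78 °C converts it into 3-(benzyloxy)-2-(bromoacetyl)-5-methoxyphenyl 4-(benzyloxy)-3-(methoxymethoxy)benzoate F3. PPh3 in toluene gives the phosphonium bromide F4, and cold aqueous NaHCO3 returns the route at 12.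

Step 9 (key step). Olefination of the electron-rich aroate carbonyl may be slow, so that expulsion of the ring A aryloxide from the tetrahedral adduct (acyl shift to carbon) or thermal decomposition takes over. The fallback abandons the ester olefination and builds C2–C3 by aldol chemistry. It sets out from 2 and 9. Claisen–Schmidt condensation (KOH, EtOH–THF, rt) gives the chalcone (E)-1-[2-(benzyloxy)-6-hydroxy-4-methoxyphenyl]-3-[4-(benzyloxy)-3-(methoxymethoxy)phenyl]prop-2-en-1-one F5. Oxidative cyclisation with I2 (cat.) in DMSO at 120 °C (oxa-Michael closure, then dehydrogenation) returns the route at 13.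

Step 10 (C3 hydroxylation). Epoxidation of the electron-poor enone may be slow enough for benzylic oxidation of the two benzyl ethers by the dioxirane to compete, and the epoxide may open incompletely. The fallback uses deprotonation instead of oxygen transfer and sets out from 13. LiN(iPr)2 in THF at −78 °C should remove H3 to give the 3-lithioflavone F6. B(OMe)3 converts it into the dimethyl boronate F7, and H2O2 with AcOH oxidises the C–B bond to C–OH, returning the route at 15.

**Further compounds**
F1 | step 8 | 2-acetyl-3-(benzyloxy)-5-methoxyphenyl 4-(benzyloxy)-3-(methoxymethoxy)benzoate | COCOc1cc(C(=O)Oc2cc(OC)cc(OCc3ccccc3)c2C(C)=O)ccc1OCc1ccccc1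
F2 | step 8 | 3-(benzyloxy)-5-methoxy-2-[1-(trimethylsilyloxy)ethenyl]phenyl 4-(benzyloxy)-3-(methoxymethoxy)benzoate | COCOc1cc(C(=O)Oc2cc(OC)cc(OCc3ccccc3)c2C(=C)O[Si](C)(C)C)ccc1OCc1ccccc1
F3 | step 8 | 3-(benzyloxy)-2-(bromoacetyl)-5-methoxyphenyl 4-(benzyloxy)-3-(methoxymethoxy)benzoate | COCOc1cc(C(=O)Oc2cc(OC)cc(OCc3ccccc3)c2C(=O)CBr)ccc1OCc1ccccc1
F4 | step 8 | {2-[2-(benzyloxy)-6-{[4-(benzyloxy)-3-(methoxymethoxy)benzoyl]oxy}-4-methoxyphenyl]-2-oxoethyl}triphenylphosphonium bromide | COCOc1cc(C(=O)Oc2cc(OC)cc(OCc3ccccc3)c2C(=O)C[P+](c2ccccc2)(c2ccccc2)c2ccccc2)ccc1OCc1ccccc1.[Br-]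
F5 | step 9 | (E)-1-[2-(benzyloxy)-6-hydroxy-4-methoxyphenyl]-3-[4-(benzyloxy)-3-(methoxymethoxy)phenyl]prop-2-en-1-one | COCOc1cc(/C=C/C(=O)c2c(O)cc(OC)cc2OCc2ccccc2)ccc1OCc1ccccc1
F6 | step 10 | {5-(benzyloxy)-2-[4-(benzyloxy)-3-(methoxymethoxy)phenyl]-7-methoxy-4-oxo-4H-chromen-3-yl}lithium | COCOc1cc(-c2oc3cc(OC)cc(OCc4ccccc4)c3c(=O)c2[Li])ccc1OCc1ccccc1
F7 | step 10 | dimethyl {5-(benzyloxy)-2-[4-(benzyloxy)-3-(methoxymethoxy)phenyl]-7-methoxy-4-oxo-4H-chromen-3-yl}boronate | COCOc1cc(-c2oc3cc(OC)cc(OCc4ccccc4)c3c(=O)c2B(OC)OC)ccc1OCc1ccccc1
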